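**Retrosynthetic overview** (azulene numbering: five-membered ring C1, C2, C3, C3a, C8a; seven-membered ring C3a, C4–C8, C8a)
1. The O4 ester is made last; the C7=C8 alkene comes from a C7 ketone through its enol triflate; the C3 carbinol comes from a C3 ketone by isopropyl addition.
2. The resulting C3/C7 diketone is opened at C3a–C8a and C7–C8 by an intramolecular de Mayo reaction (enone–alkene [2+2], then retro-aldol cleavage of C3a–C7). The precursor is a cyclopentene whose C3a carries a 4-methylpent-4-enoyl group; C8a–C8 is the alkene of that chain.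
3. Enabling feature: C3 (five-membered ring) and C7 (seven-membered ring) are 1,5-related through C3a–C8a–C8 and can both be carbonyl carbons. The tertiary C6–OH sits next to C7, so the C7 enol oxygen can be tied to O6 in a temporary five-membered cyclic carbonate that fixes enol regiochemistry and face of attack.
4. Ring order: cyclopentane C3a–C4–C5–C6–C7 first (from (S)-4-silyloxycyclopentenone; C4 and C6 set there), then the temporary dioxolanone, then in one operation the cyclobutane plus the cyclopentanone (C1–C3, C3a, C8a), and by fragmentation the seven-membered ring.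

Key step: step 8

Assumption: the C3a hydrogen of ketone 12 is taken to settle trans to the C8a methyl under the equilibrating basic conditions of step 8; compounds 1, 6 and 18 are taken as commercial.

**Step 1**
Reactants: 1 (4S)-4-[(tert-butyldimethylsilyl)oxy]cyclopent-2-en-1-one
Product: 2 (1R,4S)-4-[(tert-butyldimethylsilyl)oxy]-1-methylcyclopent-2-en-1-ol
Conditions: MeLi, Et2O, −78 °C; H2O
Reagents that add atoms: methyllithium, [Li]C
Why: 1,2-Addition of the organolithium to the enone carbonyl should occur on the face opposite the silyloxy group, which sets the tertiary carbinol (future C6) with its hydroxyl cis to the silyloxy group (future C4).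

**Step 2**
Reactants: 2 (1R,4S)-4-[(tert-butyldimethylsilyl)oxy]-1-methylcyclopent-2-en-1-ol
Product: 3 (1S,2R,4S,5R)-4-[(tert-butyldimethylsilyl)oxy]-2-methyl-6-oxabicyclo[3.1.0]hexan-2-ol (all-cis)
Conditions: VO(acac)2 (cat.), t-BuOOH, CH2Cl2, 0 °C to rt
Reagents that add atoms: tert-butyl hydroperoxide, CC(C)(C)OO
Why: Vanadium-catalysed hydroxyl-directed epoxidation of the allylic alcohol should deliver oxygen syn to the tertiary hydroxyl; both epoxide carbons lose their configuration later, and the syn geometry only serves the regiochemistry of step 3.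

**Step 3**
Reactants: 3 the all-cis epoxy alcohol
Product: 4 (1R,2S,4R)-4-[(tert-butyldimethylsilyl)oxy]-1-methylcyclopentane-1,2-diol
Conditions: LiEt3BH, THF, 0 °C to rt; H2O
Reagents that add atoms: none
Why: SN2 hydride opening of the epoxide must come from the face anti to the epoxide oxygen, where the carbon next to the quaternary carbinol is shielded by the methyl group, so hydride should enter at the carbon next to C4 and leave the secondary hydroxyl beside the tertiary one.

**Step 4**
Reactants: 4 (1R,2S,4R)-4-[(tert-butyldimethylsilyl)oxy]-1-methylcyclopentane-1,2-diol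
Product: 5 (2R,4S)-4-[(tert-butyldimethylsilyl)oxy]-2-hydroxy-2-methylcyclopentan-1-one
Conditions: IBX, DMSO, rt
Reagents that add atoms: none
Why: IBX oxidation of a vicinal diol should give the α-ketol without C–C cleavage, since only the secondary hydroxyl can be oxidised.

**Step 5**
Reactants: 5 (2R,4S)-4-[(tert-butyldimethylsilyl)oxy]-2-hydroxy-2-methylcyclopentan-1-one; 6 4-methylpent-4-enal
Product: 7 (2R,4S,5R)-4-[(tert-butyldimethylsilyl)oxy]-2-hydroxy-5-(1-hydroxy-4-methylpent-4-en-1-yl)-2-methylcyclopentan-1-one (both epimers at the side-chain carbinol carbon)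
Conditions: LiN(i-Pr)2 (2.2 equiv), THF, −78 °C; then 6, −78 °C; AcOH
Reagents that add atoms: none
Why: Lithium aldol addition of the dianion (alkoxide plus the only possible enolate, at the CH2 between the carbonyl and C4) should proceed at −78 °C, where β-elimination of the silyloxy group is slow; the new centres are erased in steps 6 and 7.

**Step 6**
Reactants: 7 the aldol adduct
Product: 8 (3S,5R)-3-[(tert-butyldimethylsilyl)oxy]-5-hydroxy-5-methyl-2-(4-methylpent-4-enoyl)cyclopentan-1-one (as its ring enol)
Conditions: Dess–Martin periodinane, NaHCO3, CH2Cl2, 0 °C to rt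
Reagents that add atoms: none
Why: Dess–Martin oxidation of the secondary carbinol should give the β-diketone, which rests as its enol; the tertiary hydroxyl cannot be oxidised.

**Step 7**
Reactants: 8 the β-diketone
Product: 9 (5S,6aR)-5-[(tert-butyldimethylsilyl)oxy]-6a-methyl-4-(4-methylpent-4-enoyl)-6,6a-dihydro-5H-cyclopenta[d][1,3]dioxol-2-one
Conditions: 1,1'-carbonyldiimidazole, DBU (cat.), CH2Cl2, 0 °C to rt
Reagents that add atoms: 1,1'-carbonyldiimidazole, O=C(n1ccnc1)n1ccnc1
Why: Cyclic carbonate formation between the tertiary hydroxyl and an enol oxygen: enol acylation is reversible while closure of the five-membered dioxolanone is not, so only the ring enol oxygen next to the carbinol carbon should be captured, which locks the C=C bond inside the cyclopentene.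

**Step 8**
Reactants: 9 the cyclic enol carbonate
Product: 12 (3aS,4S,6R,8aR)-4-[(tert-butyldimethylsilyl)oxy]-6-hydroxy-6,8a-dimethyloctahydroazulene-3,7-dione, via cyclobutane photoadduct 10 (not isolated), via cyclobutanediol 11 (not isolated)
Conditions: hν (λ ≥ 300 nm, Pyrex), MeCN, 0 °C, high dilution; then K2CO3 (cat.), MeOH, 0 °C to rt
Reagents that add atoms: none
Why: Excitation of the 2-acyl enol carbonate (a β-oxy enone whose C3a=C7 bond is held in the cyclopentene) gives the triplet, which bonds C3a to C8a of the tethered 1,1-disubstituted alkene and then C7 to C8, an intramolecular enone–alkene [2+2] photocycloaddition to cyclobutane 10; K2CO3 in methanol removes the carbonate and the cyclobutanolate of 11 undergoes retro-aldol cleavage of C3a–C7, the whole being an intramolecular de Mayo reaction, for which intramolecular de Mayo reactions of β-diketone enol esters and enol carbonates to bicyclo[5.3.0]decanediones are the closest precedent. The cyclopentanone ring (C1–C3, C3a, C8a) closes by 1,5-bonding of the excited enone to the alkene (rule of five, three-atom tether through the acyl carbon, straight rather than crossed adduct), and the seven-membered ring arises from the cyclopentane by insertion of C8a–C8 when the cyclobutane opens. C8a is controlled by the temporary ring: the dioxolanone must remain cis-fused on C6–C7, so C8 can bond to C7 only on the face that carries the C6 methyl group, which is also the face away from the C4 silyloxy group, and the cis-fused cyclobutane then places the C8a methyl on the same side of the seven-membered ring as the C6 methyl. C3a becomes an enolate carbon in the fragmentation and is reprotonated reversibly, and the trans-fused ketone (H3a anti to the C8a methyl) is expected because only in it the bulky C4 silyloxy group is trans to C3 and off the concave face. The step needs a defined enol regiochemistry, secured by the O6–O7 carbonate that allows only the ring enol, and survival of the β-silyloxy ketone, secured by the poor leaving group and the protic medium.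

**Step 9**
Reactants: 12 the hydroxy diketone
Product: 13 (3aS,4S,6R,8aR)-4-[(tert-butyldimethylsilyl)oxy]-6,8a-dimethyl-6-[(triethylsilyl)oxy]octahydroazulene-3,7-dione
Conditions: Et3SiOTf, 2,6-lutidine, CH2Cl2, −78 °C
Reagents that add atoms: triethylsilyl trifluoromethanesulfonate, CC[Si](CC)(CC)OS(=O)(=O)C(F)(F)F
Why: Silyl ether formation protects the tertiary α-hydroxyl before base chemistry at C7; at −78 °C with 2,6-lutidine the ketones should not be converted into silyl enol ethers.

**Step 10**
Reactants: 13 the bis-silyl diketone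
Product: 14 (3R,3aS,4S,6R,8aR)-4-[(tert-butyldimethylsilyl)oxy]-3-hydroxy-6,8a-dimethyl-3-(propan-2-yl)-6-[(triethylsilyl)oxy]octahydroazulen-7(1H)-one
Conditions: i-PrMgCl, LaCl3·2LiCl, THF, −20 °C; aq. NH4Cl
Reagents that add atoms: isopropylmagnesium chloride, CC(C)[Mg]Cl
Why: Lewis-acid-promoted Grignard addition should take place at the cyclopentanone only, the C7 ketone being flanked by the quaternary C6 and the neopentyl C8; attack on the face of H3a, opposite the angular C8a methyl and the C4 branch, should give the 3R carbinol.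

**Step 11**
Reactants: 14 the C3 carbinol
Product: 15 (3R,3aS,4S,6R,8aR)-4-[(tert-butyldimethylsilyl)oxy]-3-hydroxy-6,8a-dimethyl-3-(propan-2-yl)-6-[(triethylsilyl)oxy]-1,2,3,3a,4,5,6,8a-octahydroazulen-7-yl trifluoromethanesulfonate
Conditions: KN(SiMe3)2 (2.2 equiv), THF, −78 °C; PhNTf2, −78 to 0 °C; aq. NH4Cl
Reagents that add atoms: N-phenylbis(trifluoromethanesulfonimide), O=S(=O)(N(c1ccccc1)S(=O)(=O)C(F)(F)F)C(F)(F)F
Why: Enol triflate formation: the C7 ketone can enolise only towards C8 because C6 is quaternary, so trapping the potassium enolate should give a single vinyl triflate, and the hindered tertiary alkoxide is not expected to be sulfonylated.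

**Step 12**
Reactants: 15 the vinyl triflate
Product: 16 (3R,3aS,4S,6R,8aR)-4-[(tert-butyldimethylsilyl)oxy]-6,8a-dimethyl-3-(propan-2-yl)-6-[(triethylsilyl)oxy]-1,2,3,3a,4,5,6,8a-octahydroazulen-3-ol
Conditions: Pd(OAc)2 (cat.), PPh3, HCO2H, Bu3N, DMF, 60 °C
Reagents that add atoms: none
Why: Palladium-catalysed formate reduction of the vinyl triflate (oxidative addition, decarboxylation to the hydride, reductive elimination) should give the C7=C8 alkene, necessarily cis in the ring, without touching the silyl ethers.

**Step 13**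
Reactants: 16 the bis-silyl ether
Product: 17 (3R,3aS,4S,6R,8aR)-6,8a-dimethyl-3-(propan-2-yl)-1,2,3,3a,4,5,6,8a-octahydroazulene-3,4,6-triol
Conditions: Bu4NF, THF, rt to 50 °C
Reagents that add atoms: none
Why: Fluoride-mediated desilylation should remove both silyl ethers, the tertiary allylic alcohol being stable to these basic conditions.

**Step 14**
Reactants: 17 the triol; 18 4-acetoxybenzoyl chloride
Product: 19 (3R,3aS,4S,6R,8aR)-3,6-dihydroxy-6,8a-dimethyl-3-(propan-2-yl)-1,2,3,3a,4,5,6,8a-octahydroazulen-4-yl 4-(acetyloxy)benzoate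
Conditions: pyridine, DMAP (cat.), CH2Cl2, 0 °C to rt
Reagents that add atoms: none
Why: DMAP-catalysed acylation with the acid chloride should be selective for the only secondary hydroxyl, the two tertiary hydroxyls being unreactive.

**Step 15**
Reactants: 19 the acetoxybenzoate
Product: 20 (3R,3aS,4S,6R,8aR)-3,6-dihydroxy-6,8a-dimethyl-3-(propan-2-yl)-1,2,3,3a,4,5,6,8a-octahydroazulen-4-yl 4-hydroxybenzoate (target)
Conditions: K2CO3 (cat.), MeOH, 0 °C
Reagents that add atoms: none
Why: Base-catalysed transesterification should cleave the phenolic acetate much faster than the hindered secondary alkyl benzoate, giving the target.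

**Compound list**
1 | (4S)-4-[(tert-butyldimethylsilyl)oxy]cyclopent-2-en-1-one | O=C1C=C[C@@H](O[Si](C)(C)C(C)(C)C)C1 | starting material
2 | (1R,4S)-4-[(tert-butyldimethylsilyl)oxy]-1-methylcyclopent-2-en-1-ol (hydroxyl cis to silyloxy) | C[C@]1(O)C=C[C@@H](O[Si](C)(C)C(C)(C)C)C1 | intermediate
3 | (1S,2R,4S,5R)-4-[(tert-butyldimethylsilyl)oxy]-2-methyl-6-oxabicyclo[3.1.0]hexan-2-ol (epoxide oxygen, hydroxyl, silyloxy all cis) | C[C@]1(O)[C@H]2O[C@H]2[C@@H](O[Si](C)(C)C(C)(C)C)C1 | intermediate
4 | (1R,2S,4R)-4-[(tert-butyldimethylsilyl)oxy]-1-methylcyclopentane-1,2-diol (all oxygens cis) | C[C@]1(O)[C@@H](O)C[C@@H](O[Si](C)(C)C(C)(C)C)C1 | intermediate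
5 | (2R,4S)-4-[(tert-butyldimethylsilyl)oxy]-2-hydroxy-2-methylcyclopentan-1-one | C[C@]1(O)C(=O)C[C@@H](O[Si](C)(C)C(C)(C)C)C1 | intermediate
6 | 4-methylpent-4-enal | C=C(C)CCC=O | starting material
7 | (2R,4S,5R)-4-[(tert-butyldimethylsilyl)oxy]-2-hydroxy-5-(1-hydroxy-4-methylpent-4-en-1-yl)-2-methylcyclopentan-1-one (side chain trans to silyloxy; both carbinol epimers) | C=C(C)CCC(O)[C@H]1C(=O)[C@](C)(O)C[C@@H]1O[Si](C)(C)C(C)(C)C | intermediate
8 | (3S,5R)-3-[(tert-butyldimethylsilyl)oxy]-5-hydroxy-5-methyl-2-(4-methylpent-4-enoyl)cyclopentan-1-one, ring enol form | O=C(CCC(C)=C)C1=C(O)[C@](C)(O)C[C@@H]1O[Si](C)(C)C(C)(C)C | intermediate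
9 | (5S,6aR)-5-[(tert-butyldimethylsilyl)oxy]-6a-methyl-4-(4-methylpent-4-enoyl)-6,6a-dihydro-5H-cyclopenta[d][1,3]dioxol-2-one | C=C(C)CCC(=O)C1=C2OC(=O)O[C@]2(C)C[C@@H]1O[Si](C)(C)C(C)(C)C | intermediate
10 | cyclobutane photoadduct (C3a–C8a and C7–C8 bonded, C3a–C7 intact, cyclic carbonate on O6/O7, all ring fusions cis) | O=C1CC[C@]2(C)C[C@@]34OC(=O)O[C@]3(C)C[C@H](O[Si](C)(C)C(C)(C)C)[C@@]124 | intermediate
11 | cyclobutanediol (10 without the carbonate carbonyl; hydroxyls on C6 and C7) | O=C1CC[C@]2(C)C[C@@]3(O)[C@](C)(O)C[C@H](O[Si](C)(C)C(C)(C)C)[C@@]123 | intermediate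
12 | (3aS,4S,6R,8aR)-4-[(tert-butyldimethylsilyl)oxy]-6-hydroxy-6,8a-dimethyloctahydroazulene-3,7-dione (trans-fused) | O=C1CC[C@]2(C)CC(=O)[C@](C)(O)C[C@H](O[Si](C)(C)C(C)(C)C)[C@@H]12 | intermediate
13 | (3aS,4S,6R,8aR)-4-[(tert-butyldimethylsilyl)oxy]-6,8a-dimethyl-6-[(triethylsilyl)oxy]octahydroazulene-3,7-dione | O=C1CC[C@]2(C)CC(=O)[C@](C)(O[Si](CC)(CC)CC)C[C@H](O[Si](C)(C)C(C)(C)C)[C@@H]12 | intermediate
14 | (3R,3aS,4S,6R,8aR)-4-[(tert-butyldimethylsilyl)oxy]-3-hydroxy-6,8a-dimethyl-3-(propan-2-yl)-6-[(triethylsilyl)oxy]octahydroazulen-7(1H)-one | CC(C)[C@]1(O)CC[C@]2(C)CC(=O)[C@](C)(O[Si](CC)(CC)CC)C[C@H](O[Si](C)(C)C(C)(C)C)[C@H]21 | intermediate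
15 | (3R,3aS,4S,6R,8aR)-4-[(tert-butyldimethylsilyl)oxy]-3-hydroxy-6,8a-dimethyl-3-(propan-2-yl)-6-[(triethylsilyl)oxy]-1,2,3,3a,4,5,6,8a-octahydroazulen-7-yl trifluoromethanesulfonate | CC(C)[C@]1(O)CC[C@]2(C)C=C(OS(=O)(=O)C(F)(F)F)[C@](C)(O[Si](CC)(CC)CC)C[C@H](O[Si](C)(C)C(C)(C)C)[C@H]21 | intermediate
16 | (3R,3aS,4S,6R,8aR)-4-[(tert-butyldimethylsilyl)oxy]-6,8a-dimethyl-3-(propan-2-yl)-6-[(triethylsilyl)oxy]-1,2,3,3a,4,5,6,8a-octahydroazulen-3-ol | CC(C)[C@]1(O)CC[C@]2(C)C=C[C@](C)(O[Si](CC)(CC)CC)C[C@H](O[Si](C)(C)C(C)(C)C)[C@H]21 | intermediate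
17 | (3R,3aS,4S,6R,8aR)-6,8a-dimethyl-3-(propan-2-yl)-1,2,3,3a,4,5,6,8a-octahydroazulene-3,4,6-triol | CC(C)[C@]1(O)CC[C@]2(C)C=C[C@](C)(O)C[C@H](O)[C@H]21 | intermediate
18 | 4-acetoxybenzoyl chloride | CC(=O)Oc1ccc(cc1)C(Cl)=O | starting material
19 | (3R,3aS,4S,6R,8aR)-3,6-dihydroxy-6,8a-dimethyl-3-(propan-2-yl)-1,2,3,3a,4,5,6,8a-octahydroazulen-4-yl 4-(acetyloxy)benzoate | CC(C)[C@]1(O)CC[C@]2(C)C=C[C@](C)(O)C[C@H](OC(=O)c3ccc(OC(C)=O)cc3)[C@H]21 | intermediate
20 | (3R,3aS,4S,6R,8aR)-3,6-dihydroxy-6,8a-dimethyl-3-(propan-2-yl)-1,2,3,3a,4,5,6,8a-octahydroazulen-4-yl 4-hydroxybenzoate | CC(C)[C@]1(O)CC[C@]2(C)C=C[C@](C)(O)C[C@H](OC(=O)c3ccc(O)cc3)[C@H]21 | target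

**Step count and risks**
Total steps: 15. Longest linear sequence: 15 steps (1 to 20); 6 and 18 enter as commercial reagents.

Steps most likely to fail:

Step 8. The process at risk is the reprotonation at C3a after the fragmentation: the cis-fused ketone may prevail, and the base that removes the carbonate may also cause β-elimination of the C4 silyloxy group from the C3 enolate. The fallback replaces the base-labile carbonate by an acid-labile ketal, so that fragmentation and ketonisation occur without base. It sets out from 8: 2-methoxypropene with PPTS should give the isopropylidene enol ketal F1; irradiation as in step 8 should give the cyclobutane ketal F2; PPTS in methanol at 40 °C should remove the ketal, so that diol 11 fragments under non-equilibrating acidic conditions. The route is rejoined at 12.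

Step 10. The processes at risk are β-hydride reduction or enolisation of the hindered cyclopentanone by the secondary Grignard reagent, competing addition at C7, and attack from the wrong face. The fallback sets out from 13: isopropenylmagnesium bromide with LaCl3·2LiCl (an sp2 nucleophile that cannot reduce) should give the isopropenyl carbinol F3; hydrogenation of its 1,1-disubstituted alkene (H2, PtO2, ethyl acetate; no other alkene is present at this stage) returns to 14.

Step 5. The process at risk is β-elimination of the silyloxy group from the lithium enolate, or retro-aldol loss of the adduct on work-up. The fallback avoids a free enolate. It sets out from 5: Me3SiOTf and Et3N should give the bis(trimethylsilyl) enol ether F4 (enol ether plus tertiary silyl ether); Mukaiyama aldol addition to 6 (BF3·OEt2, CH2Cl2, −78 °C) with dilute acid work-up, which also removes the tertiary trimethylsilyl ether, returns to 7.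

**Further compounds**
F1 | step 8 | (5S,6aR)-5-[(tert-butyldimethylsilyl)oxy]-2,2,6a-trimethyl-4-(4-methylpent-4-enoyl)-6,6a-dihydro-5H-cyclopenta[d][1,3]dioxole (isopropylidene enol ketal) | C=C(C)CCC(=O)C1=C2OC(C)(C)O[C@]2(C)C[C@@H]1O[Si](C)(C)C(C)(C)C
F2 | step 8 | cyclobutane ketal (photoadduct of F1; analogue of 10 with an isopropylidene in place of the carbonate carbonyl) | O=C1CC[C@]2(C)C[C@@]34OC(C)(C)O[C@]3(C)C[C@H](O[Si](C)(C)C(C)(C)C)[C@@]124
F3 | step 10 | isopropenyl carbinol (analogue of 14 with prop-1-en-2-yl at C3) | C=C(C)[C@]1(O)CC[C@]2(C)CC(=O)[C@](C)(O[Si](CC)(CC)CC)C[C@H](O[Si](C)(C)C(C)(C)C)[C@H]21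
F4 | step 5 | bis(trimethylsilyl) enol ether of 5 | C[Si](C)(C)OC1=C[C@@H](O[Si](C)(C)C(C)(C)C)C[C@@]1(C)O[Si](C)(C)C
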